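**Retrosynthetic overview**

1. The 7-membered lactone and the C5 ketone come last: the C16 acrylic acid (from the C15 isopropenyl group) opens a C4–C5 epoxide at C4, then C5–OH is oxidised and C13–O is desilylated.
2. The 14-membered carbocycle is closed at C5–C6 by intramolecular Negishi coupling of a primary alkylzinc with an (E)-vinyl iodide made by Zr-catalysed carboalumination of a terminal alkyne (this brings in methyl C18).
3. The oxane ring (O, C8–C12) is released from a 6,8-dioxabicyclo[3.2.1]octane ketal by retentive AlMe3 opening (methyl C19). The ketal comes from the key step: sparteine-mediated lithiation of a C9 carbamate, acylation by a Weinreb amide (C8–C9), and closure of the ketone oxygen onto C12 of a (12S,13S)-epoxide (O–C12), with the C13 oxygen forming a temporary dioxolane.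
4. The key-step precursor comes from (R)-limonene (C1 stereocentre, C13–C14, C2–C4, C15–C17) by ring ozonolysis, ketone-to-alkyne conversion, isopropenyl Grignard addition, Johnson–Claisen rearrangement (E-C12=C13) and Shi epoxidation.
5. Enabling feature: the ring oxygen of the oxane sits on C8, so C8 is a masked ketone carbonyl five atoms from C12. C12 with its vicinal C13 hydroxyl is the retron of a trisubstituted epoxide, and the C9 oxygen makes C9 an α-oxygen carbanion. Ring order: bicyclic ketal (oxane plus temporary dioxolane), then 14-membered carbocycle, then 7-membered lactone.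

Key step: step 11

Remark (numbering): cembrane numbering of the target is used for all compounds. C1 is the ring CH bearing C15 (C17 = exocyclic CH2, C16 = lactone carbonyl); C4 carries methyl C18 and the lactone oxygen; C5 is the ketone; C8 carries methyl C19 and the ring oxygen; C9 carries OAc; C12 carries methyl C20 and the ring oxygen; C13 carries OH. The target is (1R,4R,8S,9S,12R,13S).

Remark (assumption): (+)-sparteine and the enantiomer of Shi's D-fructose-derived ketone (ent-Shi ketone, made from L-sorbose) are taken as available reagents.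

**Route**

Step 1
Reactants: 1 (R)-(+)-limonene
Product: 3 keto acetal (R)-7,7-dimethoxy-5-(prop-1-en-2-yl)heptan-2-one, via keto aldehyde 2 (not isolated)
Conditions: O3, CH2Cl2/MeOH, −78 °C; Me2S, −78 °C → rt; then TsOH (cat.), MeOH, rt
Reagents that add atoms: ozone O=[O+][O-]; methanol CO
Why: Alkene ozonolysis with reductive work-up should cleave the electron-rich trisubstituted ring alkene in preference to the 1,1-disubstituted isopropenyl group, and the aldehyde of 2 is then acetalised chemoselectively over the methyl ketone, the C1 stereocentre of limonene being untouched.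

Step 2
Reactants: 3 keto acetal
Product: 6 silyl alkyne acetal [(R)-7,7-dimethoxy-5-(prop-1-en-2-yl)hept-1-yn-1-yl]trimethylsilane, via enol phosphate 4 (not isolated), via lithium acetylide 5 (not isolated)
Conditions: LDA (1.05 equiv), THF, −78 °C; ClP(O)(OEt)2; LDA (2.3 equiv), −78 °C → rt; TMSCl, −78 °C → rt
Reagents that add atoms: chlorotrimethylsilane C[Si](C)(C)Cl
Why: Kinetic enolisation at the methyl group, O-phosphorylation and double elimination (Negishi ketone-to-alkyne protocol) should give the lithium acetylide, which is C-silylated in the flask so that the alkyne is inert in the later organolithium step.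

Step 3
Reactants: 6 silyl alkyne acetal
Product: 7 aldehyde (R)-3-(prop-1-en-2-yl)-7-(trimethylsilyl)hept-6-ynal
Conditions: oxalic acid (cat.), THF/H2O, rt
Reagents that add atoms: water O
Why: Mild acid-catalysed acetal hydrolysis should free the aldehyde without touching the C-silyl alkyne or the alkenes.

Step 4
Reactants: 7 aldehyde
Product: 8 allylic alcohol (5R)-2-methyl-5-(prop-1-en-2-yl)-9-(trimethylsilyl)non-1-en-8-yn-3-ol (both C13 epimers)
Conditions: isopropenylmagnesium bromide, THF, −78 → 0 °C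
Reagents that add atoms: isopropenylmagnesium bromide C=C(C)[Mg]Br
Why: Grignard 1,2-addition to the aldehyde brings in C12, C20 and C11; the new carbinol centre is formed without control, which is harmless because it becomes sp2 in the next step.

Step 5
Reactants: 8 allylic alcohol
Product: 9 ester ethyl (4E,7R)-4-methyl-7-(prop-1-en-2-yl)-11-(trimethylsilyl)undec-4-en-10-ynoate
Conditions: MeC(OEt)3, EtCO2H (cat.), 140 °C, EtOH distilled off
Reagents that add atoms: triethyl orthoacetate CCOC(C)(OCC)OCC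
Why: Johnson orthoester Claisen rearrangement through a chair transition state with the C14 substituent equatorial should give the (E)-trisubstituted C12=C13 alkene and add C10 and C9.

Step 6
Reactants: 9 ester
Product: 10 alcohol (4E,7R)-4-methyl-7-(prop-1-en-2-yl)-11-(trimethylsilyl)undec-4-en-10-yn-1-ol
Conditions: LiAlH4, Et2O, 0 °C
Reagents that add atoms: none
Why: Hydride reduction of the ester to the primary alcohol leaves the alkenes and the silyl alkyne untouched.

Step 7
Reactants: 10 alcohol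
Product: 11 carbamate (4E,7R)-4-methyl-7-(prop-1-en-2-yl)-11-(trimethylsilyl)undec-4-en-10-yn-1-yl N,N-diisopropylcarbamate
Conditions: iPr2NCOCl, Et3N, DMAP (cat.), CH2Cl2, reflux
Reagents that add atoms: N,N-diisopropylcarbamoyl chloride CC(C)N(C(C)C)C(Cl)=O
Why: O-Carbamoylation installs the directing, dipole-stabilising group needed for the Hoppe lithiation at C9.

Step 8
Reactants: 11 carbamate
Product: 12 epoxy carbamate 3-{(2S,3S)-2-methyl-3-[(2R)-2-(prop-1-en-2-yl)-6-(trimethylsilyl)hex-5-yn-1-yl]oxiran-2-yl}propyl N,N-diisopropylcarbamate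
Conditions: ent-Shi ketone (0.3 equiv), KHSO5 (as 2KHSO5·KHSO4·K2SO4), K2CO3, Bu4NHSO4 (cat.), MeCN/dimethoxymethane/aq. Na2B4O7 buffer, 0 °C
Reagents that add atoms: potassium peroxymonosulfate [K+].[O-]S(=O)(=O)OO
Why: Shi asymmetric epoxidation (chiral dioxirane, spiro transition state) of the electron-rich (E)-trisubstituted alkene should give the (12S,13S)-epoxide by reagent control, the isopropenyl alkene reacting much more slowly.

Step 9
Reactants: 13 methyl 3-hydroxypropanoate
Product: 14 methyl 3-(tert-butyldimethylsilyloxy)propanoate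
Conditions: TBSCl, imidazole, DMF, rt
Reagents that add atoms: tert-butyldimethylsilyl chloride CC(C)(C)[Si](C)(C)Cl
Why: Standard silylation of the primary alcohol.

Step 10
Reactants: 14 silyl ether ester
Product: 15 Weinreb amide 3-(tert-butyldimethylsilyloxy)-N-methoxy-N-methylpropanamide
Conditions: MeNH(OMe)·HCl, iPrMgCl, THF, −20 °C
Reagents that add atoms: N,O-dimethylhydroxylamine hydrochloride CNOC.Cl
Why: Weinreb amidation of the ester with the magnesium amide of N,O-dimethylhydroxylamine gives the acyl donor that carries C8, C7 and C6.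

Step 11
Reactants: 12 epoxy carbamate; 15 Weinreb amide
Product: 18 bicyclic ketal (1R,4S,5S,7S)-5-[2-(tert-butyldimethylsilyloxy)ethyl]-1-methyl-7-[(2R)-2-(prop-1-en-2-yl)-6-(trimethylsilyl)hex-5-yn-1-yl]-6,8-dioxabicyclo[3.2.1]octan-4-yl N,N-diisopropylcarbamate, via lithiated carbamate 16 (not isolated), via epoxy ketone 17 (not isolated)
Conditions: sBuLi (1.3 equiv), (+)-sparteine (1.3 equiv), Et2O, −78 °C; 15, −78 °C; AcOH, −78 → 0 °C; then CSA (excess over the diamine), CH2Cl2, 0 °C → rt, same flask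
Reagents that add atoms: none
Why: sBuLi/(+)-sparteine removes one diastereotopic C9 proton next to the carbamate oxygen to give the configurationally stable α-oxygen carbanion 16, which is acylated with retention by 15 through a chelated tetrahedral adduct (C8–C9 bond), and on acidification the freed δ,ε-epoxy ketone 17 closes by attack of the ketone oxygen on the tertiary epoxide carbon C12 (O–C12 bond) followed by capture of the C8 oxocarbenium ion by the released C13 alkoxide. The closest known reaction types are the Hoppe sparteine-mediated lithiation–substitution of alkyl carbamates with acyl electrophiles and the acid-catalysed epoxy ketone to 6,8-dioxabicyclo[3.2.1]octane cyclisation known from brevicomin and frontalin syntheses. The six-membered ring (O, C8–C12) closes 6-exo-tet at the epoxide with the carbonyl oxygen as nucleophile, and the temporary five-membered dioxolane closes by 5-endo-trig capture of the oxocarbenium ion, the normal mode of ketal formation. C9 (S) is set by the chiral diamine with retention on acylation, C12 (R) arises by stereospecific inversion of the (12S)-epoxide carbon, C13 (S) is carried over unchanged, and the ketal carbon C8 can only adopt the configuration in which its C13-oxygen bond lies on the face of the C12–C13 bond. The step needs attack at C12 and not C13, which the tertiary (Markovnikov) character of C12 and the six- over seven-membered ring preference secure, and it needs the C9 oxygen to stay out of the epoxide opening, which its carbamoylation secures. Loss of configuration at C9 is avoided because the ketone is released only under mildly acidic conditions and is consumed at once by ketalisation.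

Step 12
Reactants: 18 bicyclic ketal
Product: 19 oxane alcohol (2S,3S,6R)-2-[2-(tert-butyldimethylsilyloxy)ethyl]-6-[(1S,3R)-1-hydroxy-3-(prop-1-en-2-yl)-7-(trimethylsilyl)hept-6-yn-1-yl]-2,6-dimethyloxan-3-yl N,N-diisopropylcarbamate
Conditions: AlMe3 (6 equiv), C6F5OH (3 equiv), toluene, 0 °C → rt
Reagents that add atoms: trimethylaluminium C[Al](C)C
Why: In this organoaluminium-mediated alkylative cleavage of a bicyclic ketal, aluminium binds the less hindered dioxolane oxygen (on C13), the C8–O bond ionises to the six-membered oxocarbenium ion and methyl is delivered from the bound aluminate to the same face (retention, also the face anti to the C9 carbamate), which sets C8 (S) with C19 cis to the C13 side chain and frees the C13 hydroxyl.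

Step 13
Reactants: 19 oxane alcohol
Product: 20 bis(silyl ether) (2S,3S,6R)-2-[2-(tert-butyldimethylsilyloxy)ethyl]-6-[(1S,3R)-1-(tert-butyldimethylsilyloxy)-3-(prop-1-en-2-yl)-7-(trimethylsilyl)hept-6-yn-1-yl]-2,6-dimethyloxan-3-yl N,N-diisopropylcarbamate
Conditions: TBSOTf, 2,6-lutidine, CH2Cl2, 0 °C
Reagents that add atoms: tert-butyldimethylsilyl triflate CC(C)(C)[Si](C)(C)OS(=O)(=O)C(F)(F)F
Why: Silylation of the hindered C13 hydroxyl with the reactive triflate allows C9 to be acetylated selectively later and protects C13 during the C5 oxidation.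

Step 14
Reactants: 20 bis(silyl ether)
Product: 21 C9 alcohol (2S,3S,6R)-2-[2-(tert-butyldimethylsilyloxy)ethyl]-6-[(1S,3R)-1-(tert-butyldimethylsilyloxy)-3-(prop-1-en-2-yl)-7-(trimethylsilyl)hept-6-yn-1-yl]-2,6-dimethyloxan-3-ol
Conditions: LiAlH4, THF, reflux
Reagents that add atoms: none
Why: Reductive cleavage of the carbamate by hydride attack at the carbamoyl carbon frees the C9 hydroxyl with its configuration unchanged, at a stage where nothing else is reducible.

Step 15
Reactants: 21 C9 alcohol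
Product: 22 diol alkyne (2S,3S,6R)-6-[(1S,3R)-1-(tert-butyldimethylsilyloxy)-3-(prop-1-en-2-yl)hept-6-yn-1-yl]-2-(2-hydroxyethyl)-2,6-dimethyloxan-3-ol
Conditions: TBAF (2.5 equiv), AcOH (2.5 equiv), THF, 0 °C → rt
Reagents that add atoms: none
Why: Fluoride-mediated desilylation should cleave the C-silyl alkyne and the primary silyl ether, while the secondary silyl ether flanked by the quaternary C12 reacts far more slowly.

Step 16
Reactants: 22 diol alkyne
Product: 24 vinyl iodide diol (2S,3S,6R)-6-[(1S,3R,6E)-1-(tert-butyldimethylsilyloxy)-7-iodo-6-methyl-3-(prop-1-en-2-yl)hept-6-en-1-yl]-2-(2-hydroxyethyl)-2,6-dimethyloxan-3-ol, via vinylalane 23 (not isolated)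
Conditions: AlMe3 (5 equiv), Cp2ZrCl2 (0.3 equiv), H2O (1 equiv), CH2Cl2, −20 °C; then I2, THF, −30 → 0 °C
Reagents that add atoms: trimethylaluminium C[Al](C)C; iodine II
Why: Negishi zirconium-catalysed syn-carboalumination of the terminal alkyne places methyl C18 on C4 and aluminium on C5, and iodinolysis with retention gives the (E)-vinyl iodide, the two hydroxyls being carried as aluminium alkoxides.

Step 17
Reactants: 24 vinyl iodide diol
Product: 25 diiodide (2S,3S,6R)-6-[(1S,3R,6E)-1-(tert-butyldimethylsilyloxy)-7-iodo-6-methyl-3-(prop-1-en-2-yl)hept-6-en-1-yl]-2-(2-iodoethyl)-2,6-dimethyloxan-3-ol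
Conditions: I2, PPh3, imidazole, CH2Cl2, 0 °C
Reagents that add atoms: iodine II
Why: Appel-type iodination is selective for the primary alcohol over the hindered secondary C9 hydroxyl next to the quaternary C8.

Step 18
Reactants: 25 diiodide
Product: 26 acetate (2S,3S,6R)-6-[(1S,3R,6E)-1-(tert-butyldimethylsilyloxy)-7-iodo-6-methyl-3-(prop-1-en-2-yl)hept-6-en-1-yl]-2-(2-iodoethyl)-2,6-dimethyloxan-3-yl acetate
Conditions: Ac2O, pyridine, DMAP (cat.), CH2Cl2, rt
Reagents that add atoms: acetic anhydride CC(=O)OC(C)=O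
Why: DMAP-catalysed acetylation of the only free hydroxyl installs the C9 acetate of the target.

Step 19
Reactants: 26 acetate
Product: 28 macrocyclic triene (1R,4E,8S,9S,12R,13S)-13-(tert-butyldimethylsilyloxy)-8,12-epoxycembra-4,15(17)-dien-9-yl acetate, via alkylzinc iodide 27 (not isolated)
Conditions: Zn dust (activated with 1,2-dibromoethane/TMSCl), LiCl, THF, 40 °C; then slow addition to Pd(PPh3)4 (10 mol %), THF/DMF, 50 °C, 2 mM
Reagents that add atoms: none
Why: Zinc inserts only into the primary C–I bond (the vinyl iodide is inert to zinc dust), and intramolecular Negishi coupling at the zerovalent palladium catalyst under high dilution should close the 14-membered carbocycle at C5–C6 with retention of the (E)-alkene geometry.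

Step 20
Reactants: 28 macrocyclic triene
Product: 29 macrocyclic epoxide (1R,4S,5S,8S,9S,12R,13S)-13-(tert-butyldimethylsilyloxy)-4,5:8,12-diepoxycembr-15(17)-en-9-yl acetate
Conditions: ent-Shi ketone (0.3 equiv), KHSO5 (as 2KHSO5·KHSO4·K2SO4), K2CO3, Bu4NHSO4 (cat.), MeCN/dimethoxymethane/aq. Na2B4O7 buffer, 0 °C
Reagents that add atoms: potassium peroxymonosulfate [K+].[O-]S(=O)(=O)OO
Why: In this second Shi epoxidation the (E)-trisubstituted C4=C5 alkene reacts in preference to the isopropenyl group and the chiral dioxirane should deliver the (4S,5S)-epoxide by reagent control.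

Step 21
Reactants: 29 macrocyclic epoxide
Product: 30 allylic alcohol (1R,4S,5S,8S,9S,12R,13S)-13-(tert-butyldimethylsilyloxy)-16-hydroxy-4,5:8,12-diepoxycembr-15(17)-en-9-yl acetate
Conditions: SeO2 (0.5 equiv), tBuOOH, CH2Cl2, rt
Reagents that add atoms: selenium dioxide O=[Se]=O (oxygen carrier); tert-butyl hydroperoxide CC(C)(C)OO (terminal oxidant)
Why: Selenium dioxide allylic oxidation (ene reaction then [2,3]-shift) of the only alkene left should oxidise the isopropenyl methyl group, CH3 being preferred over the tertiary C1–H, to the primary allylic alcohol.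

Step 22
Reactants: 30 allylic alcohol
Product: 32 epoxy acid (1R,4S,5S,8S,9S,12R,13S)-9-acetoxy-13-(tert-butyldimethylsilyloxy)-4,5:8,12-diepoxycembr-15(17)-en-16-oic acid, via enal 31 (not isolated)
Conditions: TEMPO (cat.), PhI(OAc)2, CH2Cl2, rt; then NaClO2, NaH2PO4, 2-methyl-2-butene, tBuOH/H2O
Reagents that add atoms: sodium chlorite [Na+].[O-]Cl=O
Why: TEMPO-catalysed oxidation to the enal followed by Pinnick oxidation gives the 2-substituted acrylic acid under buffered conditions that spare the epoxide, the acetate and the silyl ether.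

Step 23
Reactants: 32 epoxy acid
Product: 33 hydroxy lactone (1R,4R,5S,8S,9S,12R,13S)-9-acetoxy-13-(tert-butyldimethylsilyloxy)-5-hydroxy-8,12-epoxycembr-15(17)-en-16,4-olide
Conditions: CSA (0.1 equiv), CH2Cl2, 0 °C → rt
Reagents that add atoms: none
Why: Acid-catalysed intramolecular epoxide opening by the carboxylic acid at the tertiary carbon C4 (7-exo-tet, Markovnikov, inversion) should form the α-methylene ε-lactone and set C4 (R), leaving the C5 hydroxyl.

Step 24
Reactants: 33 hydroxy lactone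
Product: 34 keto lactone (1R,4R,8S,9S,12R,13S)-9-acetoxy-13-(tert-butyldimethylsilyloxy)-5-oxo-8,12-epoxycembr-15(17)-en-16,4-olide
Conditions: Dess–Martin periodinane, NaHCO3, CH2Cl2, rt
Reagents that add atoms: none
Why: Dess–Martin oxidation converts the secondary C5 alcohol into the ketone, the quaternary C4 and the protected C13 oxygen being inert.

Step 25
Reactants: 34 keto lactone
Product: 35 target (1R,4R,8S,9S,12R,13S)-9-acetoxy-13-hydroxy-5-oxo-8,12-epoxycembr-15(17)-en-16,4-olide
Conditions: HF·pyridine, THF/pyridine, 0 °C → rt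
Reagents that add atoms: none
Why: Fluoride-mediated desilylation under buffered, non-basic conditions should free the C13 hydroxyl without acyl migration or addition to the α-methylene lactone.

**Compound list**

1 | (R)-(+)-limonene | CC1=CC[C@@H](CC1)C(C)=C | starting material
2 | (R)-6-oxo-3-(prop-1-en-2-yl)heptanal | CC(=O)CC[C@H](CC=O)C(C)=C | intermediate (not isolated)
3 | (R)-7,7-dimethoxy-5-(prop-1-en-2-yl)heptan-2-one | CC(=O)CC[C@H](CC(OC)OC)C(C)=C | intermediate
4 | diethyl (R)-7,7-dimethoxy-5-(prop-1-en-2-yl)hept-1-en-2-yl phosphate | C=C(OP(=O)(OCC)OCC)CC[C@H](CC(OC)OC)C(C)=C | intermediate (not isolated)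
5 | lithium acetylide of (R)-7,7-dimethoxy-5-(prop-1-en-2-yl)hept-1-yne | [Li]C#CCC[C@H](CC(OC)OC)C(C)=C | intermediate (not isolated)
6 | [(R)-7,7-dimethoxy-5-(prop-1-en-2-yl)hept-1-yn-1-yl]trimethylsilane | C[Si](C)(C)C#CCC[C@H](CC(OC)OC)C(C)=C | intermediate
7 | (R)-3-(prop-1-en-2-yl)-7-(trimethylsilyl)hept-6-ynal | C[Si](C)(C)C#CCC[C@H](CC=O)C(C)=C | intermediate
8 | (5R)-2-methyl-5-(prop-1-en-2-yl)-9-(trimethylsilyl)non-1-en-8-yn-3-ol (both carbinol epimers) | C[Si](C)(C)C#CCC[C@H](CC(O)C(C)=C)C(C)=C | intermediate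
9 | ethyl (4E,7R)-4-methyl-7-(prop-1-en-2-yl)-11-(trimethylsilyl)undec-4-en-10-ynoate | CCOC(=O)CC/C(C)=C/C[C@@H](CCC#C[Si](C)(C)C)C(C)=C | intermediate
10 | (4E,7R)-4-methyl-7-(prop-1-en-2-yl)-11-(trimethylsilyl)undec-4-en-10-yn-1-ol | OCCC/C(C)=C/C[C@@H](CCC#C[Si](C)(C)C)C(C)=C | intermediate
11 | (4E,7R)-4-methyl-7-(prop-1-en-2-yl)-11-(trimethylsilyl)undec-4-en-10-yn-1-yl N,N-diisopropylcarbamate | CC(C)N(C(C)C)C(=O)OCCC/C(C)=C/C[C@@H](CCC#C[Si](C)(C)C)C(C)=C | intermediate
12 | 3-{(2S,3S)-2-methyl-3-[(2R)-2-(prop-1-en-2-yl)-6-(trimethylsilyl)hex-5-yn-1-yl]oxiran-2-yl}propyl N,N-diisopropylcarbamate | CC(C)N(C(C)C)C(=O)OCCC[C@]1(C)O[C@H]1C[C@@H](CCC#C[Si](C)(C)C)C(C)=C | intermediate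
13 | methyl 3-hydroxypropanoate | COC(=O)CCO | starting material
14 | methyl 3-(tert-butyldimethylsilyloxy)propanoate | COC(=O)CCO[Si](C)(C)C(C)(C)C | intermediate
15 | 3-(tert-butyldimethylsilyloxy)-N-methoxy-N-methylpropanamide | CON(C)C(=O)CCO[Si](C)(C)C(C)(C)C | intermediate
16 | (R)-C9-lithiated derivative of 12 | CC(C)N(C(C)C)C(=O)O[C@H]([Li])CC[C@]1(C)O[C@H]1C[C@@H](CCC#C[Si](C)(C)C)C(C)=C | intermediate (not isolated)
17 | (3S)-6-(tert-butyldimethylsilyloxy)-1-{(2S,3S)-2-methyl-3-[(2R)-2-(prop-1-en-2-yl)-6-(trimethylsilyl)hex-5-yn-1-yl]oxiran-2-yl}-4-oxohexan-3-yl N,N-diisopropylcarbamate | CC(C)N(C(C)C)C(=O)O[C@H](C(=O)CCO[Si](C)(C)C(C)(C)C)CC[C@]1(C)O[C@H]1C[C@@H](CCC#C[Si](C)(C)C)C(C)=C | intermediate (not isolated)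
18 | (1R,4S,5S,7S)-5-[2-(tert-butyldimethylsilyloxy)ethyl]-1-methyl-7-[(2R)-2-(prop-1-en-2-yl)-6-(trimethylsilyl)hex-5-yn-1-yl]-6,8-dioxabicyclo[3.2.1]octan-4-yl N,N-diisopropylcarbamate | CC(C)N(C(C)C)C(=O)O[C@H]1CC[C@@]2(C)O[C@]1(CCO[Si](C)(C)C(C)(C)C)O[C@H]2C[C@@H](CCC#C[Si](C)(C)C)C(C)=C | intermediate
19 | (2S,3S,6R)-2-[2-(tert-butyldimethylsilyloxy)ethyl]-6-[(1S,3R)-1-hydroxy-3-(prop-1-en-2-yl)-7-(trimethylsilyl)hept-6-yn-1-yl]-2,6-dimethyloxan-3-yl N,N-diisopropylcarbamate | CC(C)N(C(C)C)C(=O)O[C@H]1CC[C@](C)([C@@H](O)C[C@@H](CCC#C[Si](C)(C)C)C(C)=C)O[C@@]1(C)CCO[Si](C)(C)C(C)(C)C | intermediate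
20 | (2S,3S,6R)-2-[2-(tert-butyldimethylsilyloxy)ethyl]-6-[(1S,3R)-1-(tert-butyldimethylsilyloxy)-3-(prop-1-en-2-yl)-7-(trimethylsilyl)hept-6-yn-1-yl]-2,6-dimethyloxan-3-yl N,N-diisopropylcarbamate | CC(C)N(C(C)C)C(=O)O[C@H]1CC[C@](C)([C@@H](O[Si](C)(C)C(C)(C)C)C[C@@H](CCC#C[Si](C)(C)C)C(C)=C)O[C@@]1(C)CCO[Si](C)(C)C(C)(C)C | intermediate
21 | (2S,3S,6R)-2-[2-(tert-butyldimethylsilyloxy)ethyl]-6-[(1S,3R)-1-(tert-butyldimethylsilyloxy)-3-(prop-1-en-2-yl)-7-(trimethylsilyl)hept-6-yn-1-yl]-2,6-dimethyloxan-3-ol | O[C@H]1CC[C@](C)([C@@H](O[Si](C)(C)C(C)(C)C)C[C@@H](CCC#C[Si](C)(C)C)C(C)=C)O[C@@]1(C)CCO[Si](C)(C)C(C)(C)C | intermediate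
22 | (2S,3S,6R)-6-[(1S,3R)-1-(tert-butyldimethylsilyloxy)-3-(prop-1-en-2-yl)hept-6-yn-1-yl]-2-(2-hydroxyethyl)-2,6-dimethyloxan-3-ol | O[C@H]1CC[C@](C)([C@@H](O[Si](C)(C)C(C)(C)C)C[C@@H](CCC#C)C(C)=C)O[C@@]1(C)CCO | intermediate
23 | (E)-C5-dimethylalanyl derivative of 24 (hydroxyls present as aluminium alkoxides) | O[C@H]1CC[C@](C)([C@@H](O[Si](C)(C)C(C)(C)C)C[C@@H](CC/C(C)=C/[Al](C)C)C(C)=C)O[C@@]1(C)CCO | intermediate (not isolated)
24 | (2S,3S,6R)-6-[(1S,3R,6E)-1-(tert-butyldimethylsilyloxy)-7-iodo-6-methyl-3-(prop-1-en-2-yl)hept-6-en-1-yl]-2-(2-hydroxyethyl)-2,6-dimethyloxan-3-ol | O[C@H]1CC[C@](C)([C@@H](O[Si](C)(C)C(C)(C)C)C[C@@H](CC/C(C)=C/I)C(C)=C)O[C@@]1(C)CCO | intermediate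
25 | (2S,3S,6R)-6-[(1S,3R,6E)-1-(tert-butyldimethylsilyloxy)-7-iodo-6-methyl-3-(prop-1-en-2-yl)hept-6-en-1-yl]-2-(2-iodoethyl)-2,6-dimethyloxan-3-ol | O[C@H]1CC[C@](C)([C@@H](O[Si](C)(C)C(C)(C)C)C[C@@H](CC/C(C)=C/I)C(C)=C)O[C@@]1(C)CCI | intermediate
26 | (2S,3S,6R)-6-[(1S,3R,6E)-1-(tert-butyldimethylsilyloxy)-7-iodo-6-methyl-3-(prop-1-en-2-yl)hept-6-en-1-yl]-2-(2-iodoethyl)-2,6-dimethyloxan-3-yl acetate | CC(=O)O[C@H]1CC[C@](C)([C@@H](O[Si](C)(C)C(C)(C)C)C[C@@H](CC/C(C)=C/I)C(C)=C)O[C@@]1(C)CCI | intermediate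
27 | alkylzinc iodide from 26 (C6–ZnI) | CC(=O)O[C@H]1CC[C@](C)([C@@H](O[Si](C)(C)C(C)(C)C)C[C@@H](CC/C(C)=C/I)C(C)=C)O[C@@]1(C)CC[Zn]I | intermediate (not isolated)
28 | (1R,4E,8S,9S,12R,13S)-13-(tert-butyldimethylsilyloxy)-8,12-epoxycembra-4,15(17)-dien-9-yl acetate | C=C(C)[C@@H]1CC/C(C)=C/CC[C@]2(C)O[C@](C)(CC[C@@H]2OC(C)=O)[C@@H](O[Si](C)(C)C(C)(C)C)C1 | intermediate
29 | (1R,4S,5S,8S,9S,12R,13S)-13-(tert-butyldimethylsilyloxy)-4,5:8,12-diepoxycembr-15(17)-en-9-yl acetate | C=C(C)[C@@H]1CC[C@]3(C)O[C@H]3CC[C@]2(C)O[C@](C)(CC[C@@H]2OC(C)=O)[C@@H](O[Si](C)(C)C(C)(C)C)C1 | intermediate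
30 | (1R,4S,5S,8S,9S,12R,13S)-13-(tert-butyldimethylsilyloxy)-16-hydroxy-4,5:8,12-diepoxycembr-15(17)-en-9-yl acetate | C=C(CO)[C@@H]1CC[C@]3(C)O[C@H]3CC[C@]2(C)O[C@](C)(CC[C@@H]2OC(C)=O)[C@@H](O[Si](C)(C)C(C)(C)C)C1 | intermediate
31 | (1R,4S,5S,8S,9S,12R,13S)-13-(tert-butyldimethylsilyloxy)-16-oxo-4,5:8,12-diepoxycembr-15(17)-en-9-yl acetate | C=C(C=O)[C@@H]1CC[C@]3(C)O[C@H]3CC[C@]2(C)O[C@](C)(CC[C@@H]2OC(C)=O)[C@@H](O[Si](C)(C)C(C)(C)C)C1 | intermediate (not isolated)
32 | (1R,4S,5S,8S,9S,12R,13S)-9-acetoxy-13-(tert-butyldimethylsilyloxy)-4,5:8,12-diepoxycembr-15(17)-en-16-oic acid | C=C(C(=O)O)[C@@H]1CC[C@]3(C)O[C@H]3CC[C@]2(C)O[C@](C)(CC[C@@H]2OC(C)=O)[C@@H](O[Si](C)(C)C(C)(C)C)C1 | intermediate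
33 | (1R,4R,5S,8S,9S,12R,13S)-9-acetoxy-13-(tert-butyldimethylsilyloxy)-5-hydroxy-8,12-epoxycembr-15(17)-en-16,4-olide | C=C1C(=O)O[C@]2(C)CC[C@@H]1C[C@H](O[Si](C)(C)C(C)(C)C)[C@@]1(C)CC[C@H](OC(C)=O)[C@](C)(CC[C@@H]2O)O1 | intermediate
34 | (1R,4R,8S,9S,12R,13S)-9-acetoxy-13-(tert-butyldimethylsilyloxy)-5-oxo-8,12-epoxycembr-15(17)-en-16,4-olide | C=C1C(=O)O[C@]2(C)CC[C@@H]1C[C@H](O[Si](C)(C)C(C)(C)C)[C@@]1(C)CC[C@H](OC(C)=O)[C@](C)(CCC2=O)O1 | intermediate
35 | CNP0154271.1, (1R,4R,8S,9S,12R,13S)-9-acetoxy-13-hydroxy-5-oxo-8,12-epoxycembr-15(17)-en-16,4-olide | C=C1C(=O)O[C@]2(C)CC[C@@H]1C[C@H](O)[C@@]1(C)CC[C@H](OC(C)=O)[C@](C)(CCC2=O)O1 | target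

**Step count and risks**

Total step count: 25. Longest linear sequence: 23 steps (steps 1–8 and 11–25, from limonene); steps 9–10 are a two-step branch to the Weinreb amide.

Steps most likely to fail:

- Step 11. Deprotonation or opening of the trisubstituted epoxide by sBuLi may compete with the carbamate-directed lithiation, or the C9 configuration may be lost before ketalisation. The fallback separates carbanion chemistry from the epoxide. It sets out from 11, which has no epoxide: the same sBuLi/(+)-sparteine lithiation gives the (R)-C9-lithiated carbamate F1, and acylation with 15 gives the α-carbamoyloxy ketone F2. Shi epoxidation of the C12=C13 alkene of F2 (ent-Shi ketone, KHSO5, buffered) then gives epoxy ketone 17 as an isolated compound, and CSA in CH2Cl2 closes it to 18, where the route is rejoined.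

- Step 19. Intermolecular coupling to oligomers, or protonolysis and β-hydride loss of the alkylzinc, may outrun ring closure. The fallback replaces the organozinc made in the flask by a bench-stable organoboron reagent. It sets out from 26: copper-catalysed borylation of the primary iodide (CuI, PPh3, LiOMe, B2pin2, DMF, rt) gives the primary pinacol boronate F3, and KHF2 in MeOH/H2O converts it to the potassium trifluoroborate F4. Suzuki–Miyaura macrocyclisation with the vinyl iodide (Pd(OAc)2, RuPhos, K2CO3, toluene/H2O, slow addition) comes back to the route at 28.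

- Step 23. Ionisation of the tertiary epoxide carbon may lead to hydride shift or elimination (Meinwald-type rearrangement) before the weakly nucleophilic acrylic acid captures it. The fallback forms the C4–O bond at the ether oxidation level and raises it afterwards. It sets out from 30: under CSA in CH2Cl2 the more nucleophilic primary allylic alcohol opens the epoxide at C4 to give the 3-methyleneoxepane ether F5, with C5–OH free. CrO3·2 pyridine in CH2Cl2 then oxidises the C5 alcohol to the keto ether F6 and the allylic ether methylene to the lactone carbonyl, coming back to the route at 34.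

**Further compounds**

F1 | step 11 | (R)-C9-lithiated derivative of 11 | CC(C)N(C(C)C)C(=O)O[C@H]([Li])CC/C(C)=C/C[C@@H](CCC#C[Si](C)(C)C)C(C)=C
F2 | step 11 | (4S,7E,10R)-1-(tert-butyldimethylsilyloxy)-7-methyl-3-oxo-10-(prop-1-en-2-yl)-14-(trimethylsilyl)tetradec-7-en-13-yn-4-yl N,N-diisopropylcarbamate | CC(C)N(C(C)C)C(=O)O[C@H](C(=O)CCO[Si](C)(C)C(C)(C)C)CC/C(C)=C/C[C@@H](CCC#C[Si](C)(C)C)C(C)=C
F3 | step 19 | pinacol boronate from 26 (C6–Bpin) | CC(=O)O[C@H]1CC[C@](C)([C@@H](O[Si](C)(C)C(C)(C)C)C[C@@H](CC/C(C)=C/I)C(C)=C)O[C@@]1(C)CCB1OC(C)(C)C(C)(C)O1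
F4 | step 19 | potassium trifluoroborate from F3 (C6–BF3K) | CC(=O)O[C@H]1CC[C@](C)([C@@H](O[Si](C)(C)C(C)(C)C)C[C@@H](CC/C(C)=C/I)C(C)=C)O[C@@]1(C)CC[B-](F)(F)F.[K+]
F5 | step 23 | (1R,4R,5S,8S,9S,12R,13S)-13-(tert-butyldimethylsilyloxy)-5-hydroxy-4,16:8,12-diepoxycembr-15(17)-en-9-yl acetate | C=C1CO[C@]2(C)CC[C@@H]1C[C@H](O[Si](C)(C)C(C)(C)C)[C@@]1(C)CC[C@H](OC(C)=O)[C@](C)(CC[C@@H]2O)O1
F6 | step 23 | (1R,4R,8S,9S,12R,13S)-13-(tert-butyldimethylsilyloxy)-5-oxo-4,16:8,12-diepoxycembr-15(17)-en-9-yl acetate | C=C1CO[C@]2(C)CC[C@@H]1C[C@H](O[Si](C)(C)C(C)(C)C)[C@@]1(C)CC[C@H](OC(C)=O)[C@](C)(CCC2=O)O1
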